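**Remark (assumption):** the target is read as the (E)-caffeate of natural (−)-drimenol, (5S,9S,10S) in drimane numbering: a trans-decalin with the CH2O group on C9 cis to the angular methyl on C10. Drimane numbering is used throughout: ring A = C1–C5 and C10, ring B = C5–C10, C11 = the CH2O carbon on C9.

**Retrosynthetic overview**
1. The caffeate is attached last to (−)-drimenol without protecting groups: malonic half ester from Meldrum's acid, then Knoevenagel–Doebner condensation with 3,4-dihydroxybenzaldehyde.
2. C11 and the C9 stereocentre come from 11-nordrim-7-en-9-one by Wittig methylenation of the C9 ketone and α-face hydroboration of the exocyclic alkene.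
3. Ring A is closed last and alone, through the C3–C4 bond: an MHAT/nickel hydroalkylative ring closure joins an isopropenyl group on C5 to a 3-iodopropyl arm on C10 and creates the gem-dimethyl quaternary C4 in the same event.
4. Ring B is bought as (R)-carvone; C10 is set by two enolate alkylations (methyl first, then the C1–C3 arm anti to the isopropenyl group). Ring order: ring B (carvone), then ring A (step 4); the catechol ring arrives with the aldehyde.
5. Enabling feature: ring B of the target (C5–C6–C7=C8(CH3)–C9–C10) plus C4 and one of its methyls is, atom for atom, carvone (C=O at C9, isopropenyl at C5 in the right configuration). C4 is the Markovnikov H/C adduct of that isopropenyl group, and C1–C3 are three plain CH2 groups.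

Key step: step 4

**Step 1**
Reactants: 1 (R)-(−)-carvone
Product: 3 (5R,6S)-6-methylcarvone (trans epimer major), via carvone lithium enolate 2 (not isolated)
Conditions: LiN(i-Pr)2, THF, −78 °C; then MeI, −78 → 0 °C
Reagents that add atoms: iodomethane, CI
Why: Kinetic deprotonation at the α′-CH2 gives the cross-conjugated lithium dienolate, and its SN2 methylation (enolate alkylation) places the methyl mainly trans to the isopropenyl group; this centre is planarised again in step 2, so its configuration does not matter.

**Step 2**
Reactants: 3 (5R,6S)-6-methylcarvone; 4 1-chloro-3-iodopropane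
Product: 6 (5S,6S)-6-(3-chloropropyl)-6-methylcarvone, via 6-methylcarvone lithium enolate 5 (not isolated)
Conditions: LiN(i-Pr)2, THF, −78 °C; then 4, DMPU, −78 → 0 °C
Reagents that add atoms: none
Why: Enolate alkylation (SN2 at the C–I end of 4, the C–Cl end being far slower) should occur on the enolate face opposite the neighbouring isopropenyl group, which sets the quaternary centre (later C10) with the chloropropyl arm trans and the methyl cis to the isopropenyl group, as a trans ring fusion requires.

**Step 3**
Reactants: 6 (5S,6S)-6-(3-chloropropyl)-6-methylcarvone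
Product: 7 (5S,6S)-6-(3-iodopropyl)-6-methylcarvone
Conditions: NaI, acetone, reflux
Reagents that add atoms: sodium iodide, [Na+].[I-]
Why: Finkelstein halide exchange (SN2) at the unhindered primary chloride should be driven by precipitation of NaCl, and no stereocentre is touched.

**Step 4**
Reactants: 7 (5S,6S)-6-(3-iodopropyl)-6-methylcarvone
Product: 8 (5S,10S)-11-nordrim-7-en-9-one [(4aS,8aS)-2,5,5,8a-tetramethyl-4a,5,6,7,8,8a-hexahydronaphthalen-1(4H)-one]
Conditions: Mn(dpm)3 (cat.), Ni(acac)2 (cat.), PhSiH3 (slow addition), K2CO3, (CF3)2CHOH, ClCH2CH2Cl/propylene carbonate, rt, high dilution, Ar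
Reagents that add atoms: none
Why: Proposed new method: a manganese hydride formed from Mn(dpm)3 and PhSiH3 should transfer a hydrogen atom to the CH2 terminus of the isopropenyl group (Markovnikov MHAT) to give the tertiary radical at the future C4, while low-valent nickel formed from Ni(acac)2 activates the primary C–I bond; capture of the radical by the alkylnickel and C(sp3)–C(sp3) reductive elimination from the resulting seven-membered nickelacycle would forge C3–C4. The closest known reaction type is the intermolecular manganese/nickel dual-catalytic, branch-selective hydroalkylation of 1,1-disubstituted olefins with primary alkyl iodides that builds quaternary carbons; new here is its use to close a ring. Ring A closes in a formal 6-exo-tet mode (the radical carbon replaces iodide at C3 by way of nickel). No stereocentre is created, since C4 becomes the gem-dimethyl quaternary carbon; the trans ring fusion follows from the fixed configurations at C5 and C10, whose trans-disposed arms can join only to a trans-decalin. The step needs hydrogen-atom transfer to the isopropenyl group and not to the enone, and ring closure before reduction of the radical or of the C–I bond: the electron-rich 1,1-disubstituted olefin is the fastest MHAT acceptor, the enone β-carbon is out of reach of the radical (it would give a four-membered ring), and intramolecular capture is favoured by high dilution and slow silane addition.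

**Step 5**
Reactants: 8 (5S,10S)-11-nordrim-7-en-9-one
Product: 9 (5S,10S)-drima-7,9(11)-diene
Conditions: Ph3PCH3Br, KOtBu, toluene, 90–110 °C
Reagents that add atoms: methyltriphenylphosphonium bromide, C[P+](c1ccccc1)(c1ccccc1)c1ccccc1.[Br-]
Why: Wittig methylenation with Ph3P=CH2 at elevated temperature is the standard answer to hindered ketones, and this ketone, flanked by a quaternary and a vinylic carbon, has no α-hydrogen, so ordinary enolisation cannot divert it.

**Step 6**
Reactants: 9 (5S,10S)-drima-7,9(11)-diene
Product: 11 (−)-drimenol [(5S,9S,10S)-drim-7-en-11-ol], via B-alkyl-9-BBN adduct 10 (not isolated)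
Conditions: 9-BBN, THF, 0 °C → rt; then NaOH, H2O2, 0 °C → rt
Reagents that add atoms: 9-borabicyclo[3.3.1]nonane (9-BBN), B1C2CCCC1CCC2; hydrogen peroxide, OO
Why: Hydroboration–oxidation: the bulky borane should add only to the exocyclic 1,1-disubstituted double bond (boron to the CH2; the ring trisubstituted alkene is inert to it) and deliver hydrogen to C9 from the α-face opposite the axial C10 methyl, which sets C9 with the CH2OH group cis to the angular methyl, and the oxidation proceeds with retention.

**Step 7**
Reactants: 11 (−)-drimenol; 12 Meldrum's acid (2,2-dimethyl-1,3-dioxane-4,6-dione)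
Product: 13 drimenyl hydrogen malonate
Conditions: toluene, reflux
Reagents that add atoms: none
Why: Alcoholysis of Meldrum's acid (acyl transfer to the primary alcohol with loss of acetone) is a standard route to malonic half esters and should leave the alkene and all stereocentres untouched.

**Step 8**
Reactants: 13 drimenyl hydrogen malonate; 14 3,4-dihydroxybenzaldehyde
Product: 16 (−)-drimenyl (E)-caffeate (target), via arylidene malonate half ester 15 (not isolated)
Conditions: pyridine, piperidine (cat.), rt → 50 °C
Reagents that add atoms: none
Why: Knoevenagel–Doebner condensation of a malonic half ester: piperidine-catalysed condensation should give the arylidene malonate, whose decarboxylation in pyridine gives the conjugated ester as the thermodynamically favoured E-alkene, and the free catechol is tolerated so no protecting group is needed.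

**Compound list**
1 | (R)-(−)-carvone | CC1=CC[C@@H](C(C)=C)CC1=O | starting material
2 | lithium enolate of carvone (cross-conjugated dienolate) | CC1=CC[C@@H](C(C)=C)C=C1[O-].[Li+] | intermediate
3 | (5R,6S)-6-methylcarvone [(5R,6S)-2,6-dimethyl-5-(prop-1-en-2-yl)cyclohex-2-en-1-one], trans epimer major | CC1=CC[C@@H](C(C)=C)[C@H](C)C1=O | intermediate
4 | 1-chloro-3-iodopropane | ClCCCI | starting material
5 | lithium enolate of 6-methylcarvone | CC1=CC[C@@H](C(C)=C)C(C)=C1[O-].[Li+] | intermediate
6 | (5S,6S)-6-(3-chloropropyl)-2,6-dimethyl-5-(prop-1-en-2-yl)cyclohex-2-en-1-one (chloropropyl trans to isopropenyl) | CC1=CC[C@@H](C(C)=C)[C@](C)(CCCCl)C1=O | intermediate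
7 | (5S,6S)-6-(3-iodopropyl)-2,6-dimethyl-5-(prop-1-en-2-yl)cyclohex-2-en-1-one | CC1=CC[C@@H](C(C)=C)[C@](C)(CCCI)C1=O | intermediate
8 | (4aS,8aS)-2,5,5,8a-tetramethyl-4a,5,6,7,8,8a-hexahydronaphthalen-1(4H)-one (11-nordrim-7-en-9-one, trans-fused) | CC1=CC[C@H]2C(C)(C)CCC[C@]2(C)C1=O | intermediate
9 | (5S,10S)-drima-7,9(11)-diene | CC1=CC[C@H]2C(C)(C)CCC[C@]2(C)C1=C | intermediate
10 | B-[(5S,9S,10R)-drim-7-en-11-yl]-9-borabicyclo[3.3.1]nonane | CC1=CC[C@H]2C(C)(C)CCC[C@]2(C)[C@H]1CB1C2CCCC1CCC2 | intermediate
11 | (−)-drimenol, [(1S,4aS,8aS)-2,5,5,8a-tetramethyl-1,4,4a,5,6,7,8,8a-octahydronaphthalen-1-yl]methanol | CC1=CC[C@H]2C(C)(C)CCC[C@]2(C)[C@H]1CO | intermediate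
12 | Meldrum's acid (2,2-dimethyl-1,3-dioxane-4,6-dione) | CC1(C)OC(=O)CC(=O)O1 | starting material
13 | drimenyl hydrogen malonate | CC1=CC[C@H]2C(C)(C)CCC[C@]2(C)[C@H]1COC(=O)CC(=O)O | intermediate
14 | 3,4-dihydroxybenzaldehyde | O=Cc1ccc(O)c(O)c1 | starting material
15 | 2-(drimenyloxycarbonyl)-3-(3,4-dihydroxyphenyl)prop-2-enoic acid (arylidene malonate half ester) | CC1=CC[C@H]2C(C)(C)CCC[C@]2(C)[C@H]1COC(=O)C(=Cc1ccc(O)c(O)c1)C(=O)O | intermediate
16 | [(1S,4aS,8aS)-2,5,5,8a-tetramethyl-1,4,4a,5,6,7,8,8a-octahydronaphthalen-1-yl]methyl (2E)-3-(3,4-dihydroxyphenyl)prop-2-enoate | CC1=CC[C@H]2C(C)(C)CCC[C@]2(C)[C@H]1COC(=O)/C=C/c1ccc(O)c(O)c1 | target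

**Step count**
Total steps: 8. Longest linear sequence: 8 steps, from (R)-carvone.

**Steps most likely to fail**

1. Step 4 (proposed new method). Ring closure may be outrun by simple reduction: hydrogenation of the isopropenyl group, hydrodeiodination or β-hydride elimination at the alkylnickel, or conjugate reduction of the enone by the metal hydride. The fallback uses known chemistry only, sets out from compound 3 and returns at compound 8. Compound 3 is deprotonated as in step 2 and the enolate 5 is alkylated, again anti to the isopropenyl group, with methyl 2-(bromomethyl)acrylate to give methyl 2-{[(1S,6S)-1,3-dimethyl-2-oxo-6-(prop-1-en-2-yl)cyclohex-3-en-1-yl]methyl}prop-2-enoate F1. Under Fe(acac)3/PhSiH3 in EtOH/ethylene glycol at 60 °C, the MHAT-derived tertiary radical should add to the acrylate CH2 in a 6-endo-trig Giese cyclisation and give methyl (5S,10S)-11-nor-9-oxodrim-7-ene-2-carboxylate F2 as a mixture of C2 epimers. Saponification (LiOH, THF/MeOH/H2O) would give (5S,10S)-11-nor-9-oxodrim-7-ene-2-carboxylic acid F3. Photocatalytic hydrodecarboxylation (9-mesityl-10-methylacridinium tetrafluoroborate, PhSSPh, i-Pr2NEt, CF3CH2OH, blue light) would remove the carboxyl group and deliver 8.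

2. Step 2. C-alkylation of the hindered tetrasubstituted enolate by an unactivated primary iodide may be slow, allowing proton transfer, O-alkylation and erosion of facial selectivity. The fallback sets out from compound 3 and returns at compound 7. Enolate 5 is alkylated with the far more reactive allyl bromide, anti to the isopropenyl group, to give (5S,6S)-6-allyl-6-methylcarvone F4. Chemoselective hydroboration of the monosubstituted alkene with one equivalent of 9-BBN (THF, 0 °C) would give the B-(3-substituted propyl)-9-BBN adduct F5, which is not isolated. Iodinolysis (I2, NaOMe, MeOH, 0 °C) would deliver iodide 7, bypassing step 3.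

3. Step 5. Attack of the ylide at the crowded carbonyl may be slower than reversible γ-deprotonation of the enone, giving incomplete conversion or deconjugation. The fallback sets out from compound 8 and returns at compound 9. Addition of Me3SiCH2Li/CeCl3 (THF, −78 °C), a small and weakly basic nucleophile, gives the β-hydroxysilane (5S,10S)-9-[(trimethylsilyl)methyl]-11-nordrim-7-en-9-ol F6. Peterson syn-elimination with KH in THF would give diene 9.

**Further compounds**
F1 | step 4 | methyl 2-{[(1S,6S)-1,3-dimethyl-2-oxo-6-(prop-1-en-2-yl)cyclohex-3-en-1-yl]methyl}prop-2-enoate | CC1=CC[C@@H](C(C)=C)[C@](C)(CC(=C)C(=O)OC)C1=O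
F2 | step 4 | methyl (5S,10S)-11-nor-9-oxodrim-7-ene-2-carboxylate (C2 epimers) | CC1=CC[C@H]2C(C)(C)CC(C(=O)OC)C[C@]2(C)C1=O
F3 | step 4 | (5S,10S)-11-nor-9-oxodrim-7-ene-2-carboxylic acid (C2 epimers) | CC1=CC[C@H]2C(C)(C)CC(C(=O)O)C[C@]2(C)C1=O
F4 | step 2 | (5S,6S)-6-allyl-2,6-dimethyl-5-(prop-1-en-2-yl)cyclohex-2-en-1-one | CC1=CC[C@@H](C(C)=C)[C@](C)(CC=C)C1=O
F5 | step 2 | B-{3-[(1S,6S)-1,3-dimethyl-2-oxo-6-(prop-1-en-2-yl)cyclohex-3-en-1-yl]propyl}-9-borabicyclo[3.3.1]nonane | CC1=CC[C@@H](C(C)=C)[C@](C)(CCCB2C3CCCC2CCC3)C1=O
F6 | step 5 | (5S,10S)-9-[(trimethylsilyl)methyl]-11-nordrim-7-en-9-ol | CC1=CC[C@H]2C(C)(C)CCC[C@]2(C)C1(O)C[Si](C)(C)C
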